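**Retrosynthetic overview**
- Both vinyl-carbon-to-spiro-carbon bonds (C4–C5 and C10–C6 of the 1,7-dioxadispiro[4.0.4.2]dodeca-3,9-diene-2,8-dione) are cut. The target then becomes, plus 2 HBr, the mixed bis(3,3-dibromoacrylate) of an all-trans 3,4-dibromocyclobutane-1,2-diol.
- Enabling feature: each spiro carbon is the cyclobutane carbon that carries the lactone oxygen. In the seco-ester it is a carbinol methine whose C–H lies 1,5 to the CBr2 carbon and on the same ring face as the neighbouring ring C–Br. Putting carbon in place of that H with retention gives the crowded cis relation between vinyl carbon and ring bromine, which addition to a flat C5 would not give.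
- The all-trans O/Br/Br/O array comes from anti opening of the epoxide of trans-3,4-dibromocyclobutene, and a lipase resolution fixes its absolute configuration. The diol is C2-symmetric, so its hydroxyls are homotopic and the (S)- and (R)-acids go on one after the other.
- Both acid enantiomers come from one lipase resolution of the Morita–Baylis–Hillman adduct of butanal and tert-butyl acrylate. CH2= is changed to CBr2= by ozonolysis and Ramirez olefination.
- Ring order: the cyclobutane is bought, and both butenolide rings close together in the last step.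

Key step: step 16

Assumption: both lipases are taken to show the usual preference for the (R)-type secondary carbinol (larger group of higher CIP rank); with the opposite preference the other fraction of each resolution would be carried on.
Assumption: cis-3,4-dichlorocyclobutene is taken as a catalogue chemical.

**Step 1**
Reactants: 1 cis-3,4-dichlorocyclobutene
Product: 2 (±)-trans-3,4-dibromocyclobutene
Conditions: LiBr (excess), acetone, 45 °C
Reagents that add atoms: lithium bromide, [Li+].[Br-]
Why: Finkelstein halide exchange (SN2/SN2′ at the allylic carbons, LiCl precipitating) is reversible for bromide, so the mixture should settle on the less crowded and less polar trans-dibromide, which fixes the relative configuration of the two CHBr centres.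

**Step 2**
Reactants: 2 (±)-trans-3,4-dibromocyclobutene
Product: 3 (±)-2,3-dibromo-5-oxabicyclo[2.1.0]pentane (bromines trans, one syn and one anti to the oxirane oxygen)
Conditions: dimethyldioxirane, acetone, 0 °C to rt
Reagents that add atoms: dimethyldioxirane, CC1(C)OO1
Why: Neutral dioxirane epoxidation of the strained alkene should give one racemic epoxide because the two faces of the C2-symmetric alkene are equivalent, and the acid-free medium spares the strained bicycle.

**Step 3**
Reactants: 3 (±)-2,3-dibromo-5-oxabicyclo[2.1.0]pentane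
Product: 4 (±)-all-trans-3,4-dibromocyclobutane-1,2-diyl diacetate
Conditions: Ac2O, Sc(OTf)3 (cat.), CH2Cl2, −20 °C
Reagents that add atoms: acetic anhydride, CC(=O)OC(C)=O
Why: In this Lewis-acid-catalysed acetolysis of an epoxide (anti, SN2-like opening) acetate should attack the oxirane carbon whose rear face is flanked by C–H and not by the cis C–Br bond, which gives the all-trans O/Br/Br/O array.

**Step 4**
Reactants: 4 (±)-all-trans-3,4-dibromocyclobutane-1,2-diyl diacetate
Product: 6 (1S,2S,3R,4R)-3,4-dibromocyclobutane-1,2-diol, via all-trans monoacetate 5 (not isolated)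
Conditions: Burkholderia cepacia lipase, pH 7 phosphate buffer/MTBE, 30 °C, stopped near half conversion
Reagents that add atoms: none
Why: Lipase-catalysed hydrolytic kinetic resolution with two successive selective deacylations should release only the fast enantiomer (spatially the (R,R)-cycloalkanediol type, 1S,2S by CIP because of bromine) and so sets the absolute configuration of all four ring centres.

**Step 5**
Reactants: 7 butanal; 8 tert-butyl acrylate
Product: 9 (±)-tert-butyl 2-(1-hydroxybutyl)acrylate
Conditions: DABCO, dioxane/H2O, rt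
Reagents that add atoms: none
Why: The Morita–Baylis–Hillman reaction joins the acrylate α-carbon to the aldehyde and gives the branched C3 skeleton with a racemic carbinol centre.

**Step 6**
Reactants: 9 (±)-tert-butyl 2-(1-hydroxybutyl)acrylate
Product: 10 tert-butyl (R)-2-(1-acetoxybutyl)acrylate; 11 tert-butyl (S)-2-(1-hydroxybutyl)acrylate (unreacted enantiomer)
Conditions: Pseudomonas fluorescens lipase, vinyl acetate, MTBE, 30 °C, stopped near half conversion
Reagents that add atoms: vinyl acetate, C=COC(C)=O
Why: Lipase kinetic resolution by irreversible transesterification should acylate the (R)-alcohol only, so one operation supplies both side-chain configurations that the target needs.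

**Step 7**
Reactants: 11 tert-butyl (S)-2-(1-hydroxybutyl)acrylate
Product: 12 tert-butyl (S)-2-(1-acetoxybutyl)acrylate
Conditions: Ac2O, pyridine, DMAP (cat.), CH2Cl2, 0 °C
Reagents that add atoms: acetic anhydride, CC(=O)OC(C)=O
Why: O-Acetylation leaves the C–O bond of the carbinol untouched, so the (S) configuration is kept.

**Step 8**
Reactants: 12 tert-butyl (S)-2-(1-acetoxybutyl)acrylate
Product: 14 tert-butyl (S)-3-acetoxy-2-oxohexanoate, via secondary ozonide 13 (not isolated)
Conditions: O3, CH2Cl2, −78 °C; then Me2S, to rt
Reagents that add atoms: ozone, [O-][O+]=O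
Why: Ozonolysis (Criegee mechanism) with reductive work-up cleaves the 1,1-disubstituted alkene to the α-keto ester under neutral conditions that do not touch the stereocentre.

**Step 9**
Reactants: 14 tert-butyl (S)-3-acetoxy-2-oxohexanoate
Product: 15 tert-butyl (S)-2-(1-acetoxybutyl)-3,3-dibromoacrylate
Conditions: CBr4, PPh3, CH2Cl2, 0 °C
Reagents that add atoms: carbon tetrabromide, BrC(Br)(Br)Br
Why: Ramirez dibromoolefination works on ketones activated by an adjacent ester, and at 0 °C the Wittig-type step should outrun enolisation of the α-acetoxy ketone.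

**Step 10**
Reactants: 15 tert-butyl (S)-2-(1-acetoxybutyl)-3,3-dibromoacrylate
Product: 16 (S)-2-(1-acetoxybutyl)-3,3-dibromoacrylic acid
Conditions: TFA/CH2Cl2 1:3, 0 °C to rt
Reagents that add atoms: none
Why: Acidolysis of the tert-butyl ester (E1 loss of isobutene) frees the acid without touching the acetate or the dibromoalkene.

**Step 11**
Reactants: 10 tert-butyl (R)-2-(1-acetoxybutyl)acrylate
Product: 18 tert-butyl (R)-3-acetoxy-2-oxohexanoate, via secondary ozonide 17 (not isolated)
Conditions: O3, CH2Cl2, −78 °C; then Me2S, to rt
Reagents that add atoms: ozone, [O-][O+]=O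
Why: Ozonolysis with reductive work-up, as in step 8, leaves the (R) centre untouched.

**Step 12**
Reactants: 18 tert-butyl (R)-3-acetoxy-2-oxohexanoate
Product: 19 tert-butyl (R)-2-(1-acetoxybutyl)-3,3-dibromoacrylate
Conditions: CBr4, PPh3, CH2Cl2, 0 °C
Reagents that add atoms: carbon tetrabromide, BrC(Br)(Br)Br
Why: Ramirez dibromoolefination of the activated keto group, as in step 9.

**Step 13**
Reactants: 19 tert-butyl (R)-2-(1-acetoxybutyl)-3,3-dibromoacrylate
Product: 20 (R)-2-(1-acetoxybutyl)-3,3-dibromoacrylic acid
Conditions: TFA/CH2Cl2 1:3, 0 °C to rt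
Reagents that add atoms: none
Why: Acidolysis of the tert-butyl ester, as in step 10.

**Step 14**
Reactants: 6 (1S,2S,3R,4R)-3,4-dibromocyclobutane-1,2-diol (excess); 16 (S)-2-(1-acetoxybutyl)-3,3-dibromoacrylic acid
Product: 21 (1S,2S,3R,4R)-3,4-dibromo-2-hydroxycyclobutyl (S)-2-(1-acetoxybutyl)-3,3-dibromoacrylate
Conditions: DCC, DMAP (cat.), CH2Cl2, 0 °C to rt
Reagents that add atoms: none
Why: In this Steglich esterification the two hydroxyls of the C2-symmetric diol are homotopic, so monoacylation gives a single compound and no ring centre is touched.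

**Step 15**
Reactants: 21 the monoester; 20 (R)-2-(1-acetoxybutyl)-3,3-dibromoacrylic acid
Product: 22 (1S,2S,3R,4R)-3,4-dibromocyclobutane-1,2-diyl 1-[(S)-2-(1-acetoxybutyl)-3,3-dibromoacrylate] 2-[(R)-2-(1-acetoxybutyl)-3,3-dibromoacrylate]
Conditions: DCC, DMAP (cat.), CH2Cl2, rt
Reagents that add atoms: none
Why: A second Steglich esterification puts the enantiomeric acid on the remaining hydroxyl with all six stereocentres unchanged.

**Step 16**
Reactants: 22 the mixed diester
Product: 24 the target, (5S,6S,11R,12R)-3-[(1S)-1-acetoxybutyl]-9-[(1R)-1-acetoxybutyl]-4,10,11,12-tetrabromo-1,7-dioxadispiro[4.0.4.2]dodeca-3,9-diene-2,8-dione, via mono-spirolactone 23 (not isolated)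
Conditions: Pd(P(t-Bu)3)2 (20 mol %), CsOPiv (40 mol %), Cs2CO3 (2.5 equiv), toluene, 110 °C
Reagents that add atoms: none
Why: Proposed new method: Pd(0) adds reversibly to the vinylic C–Br bond cis to the ester carbonyl, bromide is exchanged for pivalate, the 1,5-related cyclobutane methine C–H next to the ester oxygen is cleaved by concerted metalation–deprotonation, and the six-membered oxapalladacycle forms the bond from the C(Br)= carbon to the ring carbon by reductive elimination while Cs2CO3 takes up HBr. The closest known reaction types are Pd(0)-catalysed intramolecular C(sp3)–H alkenylation with bromoalkenes, methine C–H arylation of small rings to spirocycles, and mono-coupling of gem-dibromoolefins under reversible oxidative addition, but an acyloxy-bearing cyclobutane methine has not been used. Both butenolides close in the same mode, as five-membered rings by C–C reductive elimination from the palladacycle (a formal 1,5-C–H insertion), the second one on 23. Both new quaternary stereocentres are controlled by the carbinol configuration of 22, because metalation and reductive elimination each go with retention, so each vinyl carbon takes the place of H, cis to the adjacent ring bromine and trans to the other vinyl carbon. The step needs vinylic C–Br activation over ring C–Br and allylic C–OAc activation, the ring methine over propyl C–H bonds, and survival of the second vinylic bromide. These should be secured by the bulky monoligated catalyst (slow SN2-type addition to hindered cyclobutyl bromides, poor binding to the tetrasubstituted alkene, reversible addition to the product C–Br), by the higher s-character and inductive acidification of the ring C–H, and by the all-trans ring, in which every vicinal H/Br pair is syn so that the base cannot start an anti elimination.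

**Compound list**
1 | cis-3,4-dichlorocyclobutene (meso) | Cl[C@@H]1C=C[C@@H]1Cl | starting material
2 | (±)-trans-3,4-dibromocyclobutene (one enantiomer drawn) | Br[C@@H]1C=C[C@H]1Br | intermediate
3 | (±)-2,3-dibromo-5-oxabicyclo[2.1.0]pentane, bromines trans (one enantiomer drawn) | Br[C@@H]1[C@H]2O[C@H]2[C@H]1Br | intermediate
4 | (±)-all-trans-3,4-dibromocyclobutane-1,2-diyl diacetate (one enantiomer drawn) | CC(=O)O[C@@H]1[C@@H](Br)[C@H](Br)[C@H]1OC(C)=O | intermediate
5 | all-trans 3,4-dibromo-2-hydroxycyclobutyl acetate, same absolute series as 6 | CC(=O)O[C@@H]1[C@@H](Br)[C@H](Br)[C@H]1O | intermediate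
6 | (1S,2S,3R,4R)-3,4-dibromocyclobutane-1,2-diol | O[C@@H]1[C@@H](Br)[C@H](Br)[C@H]1O | intermediate
7 | butanal | CCCC=O | starting material
8 | tert-butyl acrylate | C=CC(=O)OC(C)(C)C | starting material
9 | (±)-tert-butyl 2-(1-hydroxybutyl)acrylate | CCCC(O)C(=C)C(=O)OC(C)(C)C | intermediate
10 | tert-butyl (R)-2-(1-acetoxybutyl)acrylate | CCC[C@@H](OC(C)=O)C(=C)C(=O)OC(C)(C)C | intermediate
11 | tert-butyl (S)-2-(1-hydroxybutyl)acrylate | CCC[C@H](O)C(=C)C(=O)OC(C)(C)C | intermediate
12 | tert-butyl (S)-2-(1-acetoxybutyl)acrylate | CCC[C@H](OC(C)=O)C(=C)C(=O)OC(C)(C)C | intermediate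
13 | secondary ozonide (1,2,4-trioxolane) of 12 | CCC[C@H](OC(C)=O)C1(OCOO1)C(=O)OC(C)(C)C | intermediate
14 | tert-butyl (S)-3-acetoxy-2-oxohexanoate | CCC[C@H](OC(C)=O)C(=O)C(=O)OC(C)(C)C | intermediate
15 | tert-butyl (S)-2-(1-acetoxybutyl)-3,3-dibromoacrylate | CCC[C@H](OC(C)=O)C(=C(Br)Br)C(=O)OC(C)(C)C | intermediate
16 | (S)-2-(1-acetoxybutyl)-3,3-dibromoacrylic acid | CCC[C@H](OC(C)=O)C(=C(Br)Br)C(O)=O | intermediate
17 | secondary ozonide (1,2,4-trioxolane) of 10 | CCC[C@@H](OC(C)=O)C1(OCOO1)C(=O)OC(C)(C)C | intermediate
18 | tert-butyl (R)-3-acetoxy-2-oxohexanoate | CCC[C@@H](OC(C)=O)C(=O)C(=O)OC(C)(C)C | intermediate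
19 | tert-butyl (R)-2-(1-acetoxybutyl)-3,3-dibromoacrylate | CCC[C@@H](OC(C)=O)C(=C(Br)Br)C(=O)OC(C)(C)C | intermediate
20 | (R)-2-(1-acetoxybutyl)-3,3-dibromoacrylic acid | CCC[C@@H](OC(C)=O)C(=C(Br)Br)C(O)=O | intermediate
21 | monoester of 6 with 16 | CCC[C@H](OC(C)=O)C(=C(Br)Br)C(=O)O[C@@H]1[C@@H](Br)[C@H](Br)[C@H]1O | intermediate
22 | mixed diester of 6 with 16 and 20 | CCC[C@H](OC(C)=O)C(=C(Br)Br)C(=O)O[C@@H]1[C@@H](Br)[C@H](Br)[C@H]1OC(=O)C(=C(Br)Br)[C@@H](CCC)OC(C)=O | intermediate
23 | mono-spirolactone: the (S)-side-chain butenolide closed, the (R)-dibromoacrylate still open | CCC[C@H](OC(C)=O)C1=C(Br)[C@@]2(OC1=O)[C@@H](Br)[C@H](Br)[C@H]2OC(=O)C(=C(Br)Br)[C@@H](CCC)OC(C)=O | intermediate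
24 | target | CCC[C@H](OC(C)=O)C1=C(Br)[C@@]2(OC1=O)[C@@H](Br)[C@H](Br)[C@@]21OC(=O)C([C@@H](CCC)OC(C)=O)=C1Br | target

**Step count and risks**
Total step count: 16.
Longest linear sequence: 9 steps (5, 6, 7, 8, 9, 10, 14, 15, 16).

**Steps most likely to fail**

1. Step 16.
   - What may go wrong: palladium may add to the ring C–Br bonds and strip the vicinal dibromide, ionise the allylic acetates, or cleave a propyl C–H bond instead of the hindered methine.
   - The fallback uses known chemistry and builds the four-membered ring by light instead of functionalising its C–H bonds. It sets out from 15 and returns at 24.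
   - Stille coupling of 15 with ethynyltributylstannane, at the C–Br bond trans to the branched side chain, would give tert-butyl (S,E)-2-(1-acetoxybutyl)-3-bromopent-2-en-4-ynoate F1.
   - TFA would free the enynoic acid F2.
   - NBS/KHCO3 would close it by anti 5-exo-dig bromolactonisation to the (E)-bromomethylene butenolide F3.
   - Irradiation (λ ≥ 300 nm) would dimerise F3 head to head, as 5-methylenebutenolides do. The (5S,6S,11R,12R) dimer with two (S) side chains F4 would be separated from its diastereomers.
   - Acid methanolysis stopped early would remove one of the two homotopic acetates to give the mono-alcohol F5.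
   - A Mitsunobu reaction with acetic acid would invert that carbinol and give 24.

2. Step 3.
   - What may go wrong: the Lewis acid may trigger rearrangement of the strained oxabicyclopentane (hydride shift or ring contraction), or the opening may lose its site selectivity.
   - The fallback sets out from 2, bypasses step 2 as well, and returns at 4.
   - OsO4/NMO dihydroxylation would give the cis-diol F6.
   - SO2Cl2/Et3N would give the cyclic sulfate F7.
   - CsOAc in DMF would open it with inversion at the carbon whose rear face carries no cis bromine, giving the caesium sulfate monoester F8.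
   - Acid hydrolysis would lead to the racemic form of hydroxy acetate 5, and acetylation would give 4.

3. Step 9.
   - What may go wrong: the basic ylide may enolise the α-acetoxy ketone, with erosion of configuration or loss of acetate.
   - The fallback sets out from 12, avoids the keto ester, and returns at 15.
   - Br2 addition to 12 would give the 2,3-dibromopropanoate F9.
   - Et3N would eliminate HBr to the 3-bromoacrylate F10.
   - A second Br2 addition would give the 2,3,3-tribromopropanoate F11, and DBU would eliminate HBr to 15.

**Further compounds**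
F1 | step 16 | tert-butyl (S,E)-2-(1-acetoxybutyl)-3-bromopent-2-en-4-ynoate | CCC[C@H](OC(C)=O)/C(C(=O)OC(C)(C)C)=C(\Br)C#C
F2 | step 16 | (S,E)-2-(1-acetoxybutyl)-3-bromopent-2-en-4-ynoic acid | CCC[C@H](OC(C)=O)/C(C(O)=O)=C(\Br)C#C
F3 | step 16 | (E)-3-[(1S)-1-acetoxybutyl]-4-bromo-5-(bromomethylene)furan-2(5H)-one | CCC[C@H](OC(C)=O)C1=C(Br)/C(=C\Br)OC1=O
F4 | step 16 | (5S,6S,11R,12R) head-to-head dimer with two (1S)-1-acetoxybutyl groups | CCC[C@H](OC(C)=O)C1=C(Br)[C@@]2(OC1=O)[C@@H](Br)[C@H](Br)[C@@]21OC(=O)C([C@H](CCC)OC(C)=O)=C1Br
F5 | step 16 | mono-alcohol of F4, with a (1S)-1-hydroxybutyl group on one lactone | CCC[C@H](OC(C)=O)C1=C(Br)[C@@]2(OC1=O)[C@@H](Br)[C@H](Br)[C@@]21OC(=O)C([C@H](CCC)O)=C1Br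
F6 | step 3 | (±)-3,4-trans-dibromocyclobutane-1,2-cis-diol (one enantiomer drawn) | O[C@@H]1[C@@H](Br)[C@H](Br)[C@@H]1O
F7 | step 3 | (±)-cyclic sulfate of F6 | O=S1(=O)O[C@@H]2[C@@H](Br)[C@H](Br)[C@@H]2O1
F8 | step 3 | (±)-caesium all-trans-2-acetoxy-3,4-dibromocyclobutyl sulfate | [Cs+].[O-]S(=O)(=O)O[C@@H]1[C@@H](Br)[C@H](Br)[C@H]1OC(C)=O
F9 | step 9 | tert-butyl 2-[(1S)-1-acetoxybutyl]-2,3-dibromopropanoate (epimers at C2) | CCC[C@H](OC(C)=O)C(Br)(CBr)C(=O)OC(C)(C)C
F10 | step 9 | tert-butyl 2-[(1S)-1-acetoxybutyl]-3-bromoacrylate (E/Z mixture) | CCC[C@H](OC(C)=O)C(=CBr)C(=O)OC(C)(C)C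
F11 | step 9 | tert-butyl 2-[(1S)-1-acetoxybutyl]-2,3,3-tribromopropanoate (epimers at C2) | CCC[C@H](OC(C)=O)C(Br)(C(Br)Br)C(=O)OC(C)(C)C
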